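All runs were computed on assumed constants, and the scatter is random.

Put the protic impurity first in line for the nucleophile, and read the runs that way.

| setting | epsilon | eta | delta | flask |
|---|---|---|---|---|
| electrophile | 0.50 M (fed, over 1.0 h) | 0.50 M (fed, over 1.0 h) | 0.75 M (fed, over 1.0 h) | 0.50 M (fed, over 1.0 h) |
| nucleophile | 0.40 M | 0.40 M | 0.40 M | 0.400 M |
| free base | 0.50 M | 0.50 M | 0.50 M | 0.500 M |
| protic impurity | 0.075 M | 0.30 M | 0.15 M | 0.150 M |
| remark | run made earlier | run made earlier | run made earlier |  |
| time |  |  |  | 5.0 h |

- epsilon (time / h: electrophile / %, product / %): 0.250: 24.7, 0.3; 0.833: 74.8, 8.1; 1.33: 85.3, 12.8; 2.00: 79.6, 20.1; 3.00: 73.6, 25.8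
- eta (time / h: electrophile / %, product / %): 0.667: 64.1, 5.7; 1.33: 91.6, 9.8; 2.00: 88.4, 9.2; 2.50: 86.4, 12.0; 3.00: 85.6, 12.8
- delta (time / h: electrophile / %, product / %): 0.250: 23.7, 0; 0.417: 39.3, 0.6; 0.833: 76.7, 6.6; 1.50: 86.2, 12.1; 3.00: 82.7, 19.1

(scatter of a reading: 1 percentage point)

- percentages count the whole charge, also what has not yet gone in
- the earlier runs do not show how much of nucleophile is bound; that part of a forecast is a guess

- part of the electrophile that has reacted at 5.0 h
- share of the unused nucleophile that is free and not bound as protonated nucleophile, at 5.0 h

Between 2.00 h and 3.00 h the epsilon run gained 5.7 percentage points of product, and over the same hour the eta run, with more impurity, gained 3.6 points, less than epsilon. So charge one nucleophile per impurity. In the flask that leaves 0.250 M as the margin, c(nucleophile) minus c(protic impurity). This is smaller than c(electrophile), so take the nucleophile as the limiting reagent.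

Now reckon the rate. Take epsilon's margin less its product, with its mean electrophile, and that hour reads a rate constant of 0.354 M⁻¹ h⁻¹, a rough reading from scattered numbers. On the flask's whole charges, counted as if the fed electrophile stood in at once, this gives 0.0708 M h⁻¹ as a notional starting rate, and the impurity's toll multiplies it by 0.625, down to 0.0442 M h⁻¹. Start the clock at mid-feed and let product eat both partners: my reckoning reaches 0.124 M of product at 5.0 h. By then the margin term has slowed the rate by a factor 0.504 and the electrophile term by 0.753, leaving 0.0168 M h⁻¹. I commit to 24.7% reacted, and leave the free share unreckoned, since the runs do not show binding.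

The forecast gives 29.5% reacted and 42% free, and says of the second: “The binding extent is a guess”.

The flask gives 27.9% reacted, against my 24.7%, and 97.6% free.

    electrophile + nucleophile → acid set free + product (k = 0.790 M⁻¹ h⁻¹)
    nucleophile + acid set free ⇌ protonated nucleophile, settled at all times (K = 83.0 M⁻¹)
    acid set free + free base ⇌ salt of the base, settled at all times (K = 1300 M⁻¹)
    nucleophile + protic impurity → quenched reagent (k = 6.60 M⁻¹ h⁻¹)
    2 nucleophile → homo dimer (k = 0.410 M⁻¹ h⁻¹)

At 0.298 h the flask's nucleophile has a half-life of 1.4 h by the impurity step, shorter than the 6.1 h by the product step. At 5.00 h the flask's quenched reagent stands at 0.146 M, nearly all of the 0.150 M taken off to reach the margin 0.250 M. With 1.0 M of nucleophile and the other charges as in the flask, the margin grows to 0.850 M, and the same reckoning gives 64.4% reacted. That flask gives 54.9%, with 0.239 M of homo dimer at the end.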